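A direct plan would desymmetrise phloroglucinol by two successive mono-protections to the MOM/silyl phenol A1, join it by Mitsunobu inversion to the kinetically resolved ring B epoxy carbinol A2, close ring C of the glycidyl ether A3 by epoxy–arene Friedel–Crafts alkylation, and finish by unmasking O5, double galloylation, desilylation of the bis-gallate A4 and hydrogenolysis. Its weakest steps would be:
- the two statistical mono-protections leading to A1, which would spend two steps and most of the material only to tell O5 from O7;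
- the Friedel–Crafts closure of A3, where the choice between the two ortho carbons, and so the whole O5/O7 assignment, would rest on a steric bias alone (after a Mitsunobu step at an ionisable p-alkoxybenzylic carbinol);
- the fluoride desilylation of A4, which would set a phenoxide free beside a phenyl gallate on the most precious intermediate.

**Plan of the new route**

Cuts: both gallate C–O bonds at once (14), then C3–H (dynamic reduction of racemic ketone 13, whose C2–H is labile between O1, ring B and C3=O), then O1–C8a with a drop of one oxidation level to furyl carbinol 8, then C2–C1' and the furan (Feist–Benary).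
Enabling feature: ring A is a phloroglucinol, i.e. the enol of a 5-oxygenated cyclohexane-1,3-dione with C5 and C8a equivalent and O7 on the C4a–C7 axis. The unit O–C8a=C4a–C4=C3 is carried as a furan, and the two electrons removed in its Achmatowicz oxidation are exactly those ring A lacks for aromaticity.
Ring order: B (bought), A as a saturated dione, furan, ring C by ring expansion, ring A aromatic last.
O5 stays a ketone and O7 an alkyl ether until then, so nothing is desymmetrised, no bond is closed onto an aromatic ring A, C2 is never a substitution centre, and only benzyl groups remain at the end.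

Key step: step 6

Remark: the (R,R) catalyst in step 7 is written on the assumption that C2, with its aryl and ether substituents, takes the place of the aryl group of an aryl alkyl ketone in the usual transition-state model; should a test reduction show the opposite sense, the equally available (S,S) catalyst would be used. Flavan numbering is used for ring positions of the core and its precursors.

**Route**

Step 1
Reactants: 1 phloroglucinol
Product: 2 5-hydroxycyclohexane-1,3-dione (dihydrophloroglucinol)
Conditions: NaBH4 (1.0 equiv), H2O, 0 °C → rt, N2; then HCl to pH 4, 0 °C; freeze-drying, used crude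
Reagents that add atoms: none
Why: Partial reduction of a phenol through its keto tautomer: borohydride adds to one carbonyl of the triketo form of the phloroglucinolate and stops there because the product is held as the unreactive 1,3-dione enolate (the known reduction of phloroglucinol to dihydrophloroglucinol); 2 is achiral, C5 lying on its mirror plane.

Step 2
Reactants: 2 5-hydroxycyclohexane-1,3-dione
Product: 4 6-hydroxy-6,7-dihydro-1-benzofuran-4(5H)-one (racemic), via hydroxydihydrofuran adduct 3 (not isolated)
Conditions: ClCH2CHO (50% aq., 1.2 equiv), NaHCO3 (1.0 equiv), H2O, 0 °C → rt; then H2SO4 (cat., pH 1–2), EtOAc, rt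
Reagents that add atoms: chloroacetaldehyde, ClCC=O
Why: Feist–Benary furan annulation: the dione carbon adds to the aldehyde, the enol oxygen displaces chloride to give 3, and acid dehydrates 3 to the furan; the two carbonyls of 2 are equivalent, so one constitution results, and the hydroxyl-bearing carbon (racemic) is a centre that is erased later.

Step 3
Reactants: 4 6-hydroxy-6,7-dihydro-1-benzofuran-4(5H)-one
Product: 5 6-(benzyloxy)-6,7-dihydro-1-benzofuran-4(5H)-one (racemic)
Conditions: BnOC(=NH)CCl3 (1.5 equiv), TfOH (5 mol %), CH2Cl2–cyclohexane, 0 °C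
Reagents that add atoms: benzyl 2,2,2-trichloroacetimidate, N=C(OCc1ccccc1)C(Cl)(Cl)Cl
Why: Acid-catalysed O-benzylation with the trichloroacetimidate forms the ether without generating an enolate, so the β-hydroxy ketone should not undergo E1cB loss of water, and the acyl-deactivated furan should not compete for the benzyl cation equivalent.

Step 4
Reactants: 5 6-(benzyloxy)-6,7-dihydro-1-benzofuran-4(5H)-one
Product: 6 6-(benzyloxy)-4-oxo-4,5,6,7-tetrahydro-1-benzofuran-2-carbaldehyde (racemic)
Conditions: POCl3 (1.2 equiv), DMF, 0 °C → rt; then aq. NaOAc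
Reagents that add atoms: N,N-dimethylformamide, CN(C)C=O; water, O
Why: Vilsmeier–Haack formylation at the only free α-position of the furan, which is also the one not deactivated by the neighbouring acyl-bearing carbon; at or below room temperature the weakly enolised conjugated ketone should not be chloroformylated.

Step 5
Reactants: 6 6-(benzyloxy)-4-oxo-4,5,6,7-tetrahydro-1-benzofuran-2-carbaldehyde; 7 3,4-bis(benzyloxy)phenylboronic acid (1.5 equiv)
Product: 8 6-(benzyloxy)-2-{[3,4-bis(benzyloxy)phenyl](hydroxy)methyl}-6,7-dihydro-1-benzofuran-4(5H)-one (mixture of stereoisomers)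
Conditions: [Rh(acac)(coe)2] (3 mol %), P(t-Bu)3 (3 mol %), DME–H2O, rt
Reagents that add atoms: none
Why: Rhodium-catalysed 1,2-addition of an arylboronic acid to an aldehyde runs without added base and discriminates the aldehyde from the furan-conjugated ketone, so the β-benzyloxy ketone should survive; the new carbinol centre is formed without control, which is harmless because step 6 makes it labile.

Step 6
Reactants: 8 6-(benzyloxy)-2-{[3,4-bis(benzyloxy)phenyl](hydroxy)methyl}-6,7-dihydro-1-benzofuran-4(5H)-one
Product: 13 7-(benzyloxy)-2-[3,4-bis(benzyloxy)phenyl]-5-hydroxychroman-3-one (racemic), via hemiketal pyranone 9 (not isolated), via hemiketal trifluoroacetate 10 (not isolated), via oxidopyrylium betaine 11 (not isolated), via cross-conjugated dienone 12 (not isolated)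
Conditions: NBS (1.0 equiv), NaHCO3, NaOAc, THF–H2O (4:1), 0 °C; Na2S2O3, extraction; then (CF3CO)2O (1.1 equiv), Et3N (4 equiv), CH2Cl2 (0.02 M), −78 °C → rt, Ar; MeOH–aq. NaHCO3
Reagents that add atoms: water, O
Why: Proposed new method: NBS and water oxidise the furan to a cis-2-ene-1,4-dione, and the carbinol oxygen adds to the former furan carbon C8a to close ring C as hemiketal 9 (6-exo-trig addition to a carbonyl, the Achmatowicz rearrangement; because the 2-alkylidene-5-benzyloxycyclohexane-1,3-dione is symmetric about the C4a–C7 axis, closure on either ring carbonyl gives the same constitution). O-Trifluoroacetylation makes the hemiketal oxygen a leaving group (10), and triethylamine removes C2–H so that it is expelled with the pyran ring intact, as in the amine-induced formation of 3-oxidopyrylium betaines from pyranulose esters, to give betaine 11. Two amine-mediated proton shifts follow, C8–H to C2 (dienone 12) and then C7–H to C4 through the extended enolate, and enolisation of C5=O makes ring A aromatic; ring A is thus not closed but aromatised, its six carbons being those of the dione. The closest known reactions are the Achmatowicz rearrangement, the dehydration of tertiary hemiketals with (CF3CO)2O and an amine, and the base-induced isoaromatisation of alkylidenecyclohexenones to phenols; their coupling on a ring-fused furan, by which the two electrons taken from the furan end up as the aromaticity of ring A, has not been shown. No stereocentre is created: the carbinol centre becomes the configurationally labile C2 and the benzyloxy-bearing carbon becomes aromatic C7, so all stereoisomers of 8 should converge on racemic 13. The step needs the proton shifts to outrun loss of benzyl alcohol from C7 and opening of ring C (which would let a resorcinol reclose on C3 to a benzofuran); the first should be secured by basic conditions, under which benzyloxide is a poor leaving group while aromatisation is irreversible, the second by acylating the hemiketal cold before any base-induced chemistry starts, and the O1/O5/O7 assignment needs no selectivity at all, since O5 is the ketone oxygen, O7 the ether on the symmetry axis and O1 the carbinol oxygen.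

Step 7
Reactants: 13 7-(benzyloxy)-2-[3,4-bis(benzyloxy)phenyl]-5-hydroxychroman-3-one (racemic)
Product: 14 (2R,3R)-7-(benzyloxy)-2-[3,4-bis(benzyloxy)phenyl]chroman-3,5-diol
Conditions: RuCl[(R,R)-TsDPEN](p-cymene) (2 mol %), HCO2H–Et3N (1:1), DMF, 30 °C, Ar
Reagents that add atoms: none
Why: Noyori-type asymmetric transfer hydrogenation under dynamic kinetic resolution (known for α-aryl and α-oxy cyclic ketones): C2–H, flanked by O1, ring B and C3=O, should epimerise through the enol in the amine buffer faster than hydride transfer, the catalyst should reduce one enantiomer of 13 much faster and deliver hydride to C3 anti to the 2-aryl group, so that C3 is set by the catalyst and C2 by the cis preference, giving the (2R,3R)-diol.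

Step 8
Reactants: 14 (2R,3R)-7-(benzyloxy)-2-[3,4-bis(benzyloxy)phenyl]chroman-3,5-diol; 15 3,4,5-tris(benzyloxy)benzoic acid (3 equiv)
Product: 16 (2R,3R)-7-(benzyloxy)-2-[3,4-bis(benzyloxy)phenyl]chroman-3,5-diyl bis[3,4,5-tris(benzyloxy)benzoate]
Conditions: DCC (3 equiv), DMAP (0.5 equiv), CH2Cl2, rt
Reagents that add atoms: none
Why: Steglich esterification acylates the phenolic 5-OH and the axial secondary 3-OH in one operation; these are the only free hydroxyls, so no selectivity is asked for, and C2 is no longer α to a carbonyl and cannot epimerise.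

Step 9
Reactants: 16 (2R,3R)-7-(benzyloxy)-2-[3,4-bis(benzyloxy)phenyl]chroman-3,5-diyl bis[3,4,5-tris(benzyloxy)benzoate]
Product: 17 (−)-epicatechin 3,5-di-O-gallate, (2R,3R)-2-(3,4-dihydroxyphenyl)-7-hydroxychroman-3,5-diyl bis(3,4,5-trihydroxybenzoate)
Conditions: H2 (1 atm), 20% Pd(OH)2/C, THF–MeOH, rt
Reagents that add atoms: none
Why: Hydrogenolysis of all nine benzyl ethers under neutral conditions should leave the two gallate esters, the C2–O1 ether and both stereocentres untouched.

**Compound list**

1 | phloroglucinol (benzene-1,3,5-triol) | Oc1cc(O)cc(O)c1 | starting material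
2 | 5-hydroxycyclohexane-1,3-dione (dihydrophloroglucinol) | O=C1CC(O)CC(=O)C1 | intermediate
3 | 3,6-dihydroxy-3,5,6,7-tetrahydro-1-benzofuran-4(2H)-one (mixture of diastereomers) | O=C1CC(O)CC2=C1C(O)CO2 | intermediate
4 | 6-hydroxy-6,7-dihydro-1-benzofuran-4(5H)-one (racemic) | O=C1CC(O)Cc2occc12 | intermediate
5 | 6-(benzyloxy)-6,7-dihydro-1-benzofuran-4(5H)-one (racemic) | O=C1CC(OCc2ccccc2)Cc2occc12 | intermediate
6 | 6-(benzyloxy)-4-oxo-4,5,6,7-tetrahydro-1-benzofuran-2-carbaldehyde (racemic) | O=Cc1cc2c(o1)CC(OCc1ccccc1)CC2=O | intermediate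
7 | 3,4-bis(benzyloxy)phenylboronic acid | OB(O)c1ccc(OCc2ccccc2)c(OCc2ccccc2)c1 | starting material
8 | 6-(benzyloxy)-2-{[3,4-bis(benzyloxy)phenyl](hydroxy)methyl}-6,7-dihydro-1-benzofuran-4(5H)-one (mixture of stereoisomers) | OC(c1ccc(OCc2ccccc2)c(OCc2ccccc2)c1)c1cc2c(o1)CC(OCc1ccccc1)CC2=O | intermediate
9 | 7-(benzyloxy)-2-[3,4-bis(benzyloxy)phenyl]-8a-hydroxy-6,7,8,8a-tetrahydro-2H-chromene-3,5-dione (mixture of stereoisomers) | O=C1C=C2C(=O)CC(OCc3ccccc3)CC2(O)OC1c1ccc(OCc2ccccc2)c(OCc2ccccc2)c1 | intermediate
10 | 7-(benzyloxy)-2-[3,4-bis(benzyloxy)phenyl]-3,5-dioxo-3,5,6,7,8,8a-hexahydro-2H-chromen-8a-yl trifluoroacetate (mixture of stereoisomers) | O=C1C=C2C(=O)CC(OCc3ccccc3)CC2(OC(=O)C(F)(F)F)OC1c1ccc(OCc2ccccc2)c(OCc2ccccc2)c1 | intermediate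
11 | 7-(benzyloxy)-2-[3,4-bis(benzyloxy)phenyl]-5-oxo-5,6,7,8-tetrahydrochromenylium-3-olate (racemic) | [O-]c1cc2C(=O)CC(OCc3ccccc3)Cc2[o+]c1-c1ccc(OCc2ccccc2)c(OCc2ccccc2)c1 | intermediate
12 | 7-(benzyloxy)-2-[3,4-bis(benzyloxy)phenyl]-6,7-dihydro-2H-chromene-3,5-dione (mixture of stereoisomers) | O=C1C=C2C(=O)CC(OCc3ccccc3)C=C2OC1c1ccc(OCc2ccccc2)c(OCc2ccccc2)c1 | intermediate
13 | 7-(benzyloxy)-2-[3,4-bis(benzyloxy)phenyl]-5-hydroxychroman-3-one (racemic) | O=C1Cc2c(O)cc(OCc3ccccc3)cc2OC1c1ccc(OCc2ccccc2)c(OCc2ccccc2)c1 | intermediate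
14 | (2R,3R)-7-(benzyloxy)-2-[3,4-bis(benzyloxy)phenyl]chroman-3,5-diol | Oc1cc(OCc3ccccc3)cc2c1C[C@@H](O)[C@@H](c1ccc(OCc3ccccc3)c(OCc3ccccc3)c1)O2 | intermediate
15 | 3,4,5-tris(benzyloxy)benzoic acid | OC(=O)c1cc(OCc2ccccc2)c(OCc2ccccc2)c(OCc2ccccc2)c1 | starting material
16 | (2R,3R)-7-(benzyloxy)-2-[3,4-bis(benzyloxy)phenyl]chroman-3,5-diyl bis[3,4,5-tris(benzyloxy)benzoate] | O=C(Oc1cc(OCc3ccccc3)cc2c1C[C@@H](OC(=O)c3cc(OCc4ccccc4)c(OCc4ccccc4)c(OCc4ccccc4)c3)[C@@H](c3ccc(OCc4ccccc4)c(OCc4ccccc4)c3)O2)c1cc(OCc2ccccc2)c(OCc2ccccc2)c(OCc2ccccc2)c1 | intermediate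
17 | (−)-epicatechin 3,5-di-O-gallate | O=C(Oc1cc(O)cc2c1C[C@@H](OC(=O)c1cc(O)c(O)c(O)c1)[C@@H](c1ccc(O)c(O)c1)O2)c1cc(O)c(O)c(O)c1 | target

**Count and risks**

Total step count: 9. Longest linear sequence: 9 steps (1 → 17); compounds 7 and 15 are bought.

Steps most likely to fail:

Step 6 (proposed new method). Benzyl alcohol may be lost from C7 at the betaine or dienone stage faster than the proton shifts that aromatise ring A, ring C may open and the liberated resorcinol reclose on C3 to a benzofuran, or the betaine may dimerise. The fallback uses known reactions and runs from dione 2 back to ketone 13. Wittig homologation of commercial 3,4-bis(benzyloxy)benzaldehyde with Ph3P=CHCHO would give (E)-3-[3,4-bis(benzyloxy)phenyl]prop-2-enal F1. Its Knoevenagel condensation with 2 and oxa-6π electrocyclisation (ethylenediammonium diacetate, MeOH) would give 2-[3,4-bis(benzyloxy)phenyl]-7-hydroxy-7,8-dihydro-2H-chromen-5(6H)-one F2, which would be benzylated as in step 3 to 7-(benzyloxy)-2-[3,4-bis(benzyloxy)phenyl]-7,8-dihydro-2H-chromen-5(6H)-one F3. α-Selenation (LiN(i-Pr)2, PhSeCl, THF, −78 °C) to 7-(benzyloxy)-2-[3,4-bis(benzyloxy)phenyl]-6-(phenylselanyl)-7,8-dihydro-2H-chromen-5(6H)-one F4 and selenoxide elimination (H2O2) would aromatise ring A to 7-(benzyloxy)-2-[3,4-bis(benzyloxy)phenyl]-2H-chromen-5-ol F5. Hydroboration–oxidation (BH3·THF; NaOH, H2O2) would give racemic trans-7-(benzyloxy)-2-[3,4-bis(benzyloxy)phenyl]chroman-3,5-diol F6, and Parikh–Doering oxidation (SO3·pyridine, DMSO, i-Pr2NEt) would return to 13. Ring A is still carried as the dione and aromatised late, so O5 and O7 stay distinct, but ring C is then made by condensation and electrocyclisation and the C3 oxygen is introduced separately.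

Step 7. Enolisation at C2 may be too slow relative to hydride transfer (so that only a kinetic resolution results), the catalyst may discriminate the faces poorly or in the opposite sense, or the electron-rich ketone may be oxidised by air in the amine buffer. The fallback runs from 13 to 14. Reduction with LiBH(s-Bu)3 (THF, −78 °C), a reagent known to give 2,3-cis-flavan-3-ols from flavan-3-ones, would give the racemic cis-diol, that is 14 together with its enantiomer (2S,3S)-7-(benzyloxy)-2-[3,4-bis(benzyloxy)phenyl]chroman-3,5-diol F7. The two would be separated by chromatography on a chiral stationary phase, and F7 would be returned to 13 by Parikh–Doering oxidation and reduced again. Stereocontrol would then rest on substrate-controlled hydride delivery plus resolution with recycling, not on a dynamic catalytic reduction.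

Step 3. Acid may dehydrate the β-hydroxy ketone (which would lead on to a benzofuranol by aromatisation), or the benzyl cation equivalent may alkylate the furan carbon. The fallback runs from 4 to 5. Silylation (Et3SiCl, imidazole, DMF) would give 6-(triethylsilyloxy)-6,7-dihydro-1-benzofuran-4(5H)-one F8, and reductive etherification with benzaldehyde (Et3SiH, BiBr3 cat., MeCN, 0 °C) would give 5; here the ether C–O bond is formed by reduction of an oxocarbenium ion, and neither a benzyl cation nor an alkoxide is involved.

**Further compounds**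

F1 | step 6 | (E)-3-[3,4-bis(benzyloxy)phenyl]prop-2-enal | O=C/C=C/c1ccc(OCc2ccccc2)c(OCc2ccccc2)c1
F2 | step 6 | 2-[3,4-bis(benzyloxy)phenyl]-7-hydroxy-7,8-dihydro-2H-chromen-5(6H)-one (mixture of stereoisomers) | O=C1CC(O)CC2=C1C=CC(c1ccc(OCc3ccccc3)c(OCc3ccccc3)c1)O2
F3 | step 6 | 7-(benzyloxy)-2-[3,4-bis(benzyloxy)phenyl]-7,8-dihydro-2H-chromen-5(6H)-one (mixture of stereoisomers) | O=C1CC(OCc3ccccc3)CC2=C1C=CC(c1ccc(OCc3ccccc3)c(OCc3ccccc3)c1)O2
F4 | step 6 | 7-(benzyloxy)-2-[3,4-bis(benzyloxy)phenyl]-6-(phenylselanyl)-7,8-dihydro-2H-chromen-5(6H)-one (mixture of stereoisomers) | O=C1C([Se]c3ccccc3)C(OCc3ccccc3)CC2=C1C=CC(c1ccc(OCc3ccccc3)c(OCc3ccccc3)c1)O2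
F5 | step 6 | 7-(benzyloxy)-2-[3,4-bis(benzyloxy)phenyl]-2H-chromen-5-ol (racemic) | Oc1cc(OCc3ccccc3)cc2c1C=CC(c1ccc(OCc3ccccc3)c(OCc3ccccc3)c1)O2
F6 | step 6 | trans-7-(benzyloxy)-2-[3,4-bis(benzyloxy)phenyl]chroman-3,5-diol (racemic; the 2R,3S enantiomer is drawn) | Oc1cc(OCc3ccccc3)cc2c1C[C@H](O)[C@@H](c1ccc(OCc3ccccc3)c(OCc3ccccc3)c1)O2
F7 | step 7 | (2S,3S)-7-(benzyloxy)-2-[3,4-bis(benzyloxy)phenyl]chroman-3,5-diol | Oc1cc(OCc3ccccc3)cc2c1C[C@H](O)[C@H](c1ccc(OCc3ccccc3)c(OCc3ccccc3)c1)O2
F8 | step 3 | 6-(triethylsilyloxy)-6,7-dihydro-1-benzofuran-4(5H)-one (racemic) | O=C1CC(O[Si](CC)(CC)CC)Cc2occc12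
A1 | direct plan | 3-(methoxymethoxy)-5-(triisopropylsilyloxy)phenol | COCOc1cc(O)cc(O[Si](C(C)C)(C(C)C)C(C)C)c1
A2 | direct plan | (S)-[3,4-bis(benzyloxy)phenyl][(2R)-oxiran-2-yl]methanol | C1[C@@H](O1)[C@H](c1ccc(OCc2ccccc2)c(OCc2ccccc2)c1)O
A3 | direct plan | (2R)-2-{(R)-[3,4-bis(benzyloxy)phenyl][3-(methoxymethoxy)-5-(triisopropylsilyloxy)phenoxy]methyl}oxirane | C1[C@@H](O1)[C@@H](c1ccc(OCc2ccccc2)c(OCc2ccccc2)c1)Oc1cc(OCOC)cc(O[Si](C(C)C)(C(C)C)C(C)C)c1
A4 | direct plan | (2R,3R)-2-[3,4-bis(benzyloxy)phenyl]-7-(triisopropylsilyloxy)chroman-3,5-diyl bis[3,4,5-tris(benzyloxy)benzoate] | O=C(Oc1cc(O[Si](C(C)C)(C(C)C)C(C)C)cc2c1C[C@@H](OC(=O)c3cc(OCc4ccccc4)c(OCc4ccccc4)c(OCc4ccccc4)c3)[C@@H](c3ccc(OCc4ccccc4)c(OCc4ccccc4)c3)O2)c1cc(OCc2ccccc2)c(OCc2ccccc2)c(OCc2ccccc2)c1
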